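The earlier runs and the new flask come from a simulation from invented constants.

In a one-step world, with c(dissolved substrate) held fixed and coupling partner reacting in a pseudo-first-order step that nothing reverses or consumes further, target follows c(coupling partner) in proportion, which is a slope of one on a log-log plot. The earlier runs test this, and the flask is asked about later than any reading.

| setting | green | amber | red | flask |
|---|---|---|---|---|
| solid substrate | 21 mM | 21 mM | 10 mM | 21 mM |
| coupling partner | 12 mM | 46 mM | 23.1 mM | 23.1 mM |
| remark | run made earlier | run made earlier | run made earlier |  |
| time |  |  |  | 2.0 min |

| run | time / s | target / % |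
|---|---|---|
| green | 15.0 | 2 |
| green | 30.0 | 4 |
| green | 40.0 | 7 |
| green | 60.0 | 6 |
| green | 80.0 | 5 |
| green | 90.0 | 4 |
| amber | 10.0 | 4 |
| amber | 15.0 | 7 |
| amber | 25.0 | 16 |
| amber | 40.0 | 16 |
| amber | 60.0 | 20 |
| amber | 80.0 | 19 |
| amber | 90.0 | 16 |
| red | 20.0 | 13 |
| red | 40.0 | 26 |
| red | 60.0 | 30 |
| red | 80.0 | 27 |
| red | 90.0 | 28 |

(readings scatter by 1.5 percentage points)

- in percentages every species weighs as the solid substrate in it: one side product counts as two
- as a solid, counted per litre of solution: solid substrate
- steps under discussion: solid substrate <-> dissolved substrate; dissolved substrate + coupling partner -> target; dissolved substrate + target -> side product; solid substrate -> decomposition product; coupling partner -> decomposed reagent; 2 coupling partner -> self-condensation product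
- at the start none of the solid substrate is in solution

- the target standing at 2.0 min, as a percentage of the solid substrate charged
- the change that raises the amount of target at 2.0 min, in percent of the solid substrate charged most ("none" if none brings more than 2 percentage points) (epsilon / beta / gamma / none)
- amount of target at 2.0 min, in percent of the solid substrate charged, after epsilon

The readings of target climb and then fall in both runs with the same solid charge: green's highest reading is 7% at 40.0 s, amber's 20% at 60.0 s. Dividing the logarithm of that ratio by the logarithm of the ratio of charges gives 0.781, the peak order, the power of the coupling partner charge to which peak target rises. It is a reading, carrying the scatter of 1.5 percentage points. With the solid charge held, doubling the coupling partner charge then multiplies peak target by 1.72, and this reckoning assumes the same factor at 2.0 min.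

That doubled flask holds 46.2 mM of coupling partner, practically amber's 46 mM, on the same solid charge, so amber can stand in for epsilon. Amber's readings fell from 20% at 60.0 s to 16% at 90.0 s, and repeating that factor over the equal stretch up to 2.0 min gives an estimate of 12.8%. Dividing by 1.72 gives this reckoning's 7.45% for the flask, a gain of 5.4 points from epsilon against the margin of 2 points.

The forecast, reckoned separately, gives 8%, chooses epsilon and gives 13% after it, holding that “neither solubility nor dissolution looks like the useful lever”.

The flask gives 9.99%. The choice is epsilon, worth 4.9 points and reaching 14.9%, while beta brings −0.28 points and gamma 0.68 points.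

    solid substrate ⇌ dissolved substrate, rate k1*(cs1 - [dissolved substrate]) while solid is left; crystals form when [dissolved substrate] > cs1 (solubility = 8.90 mM, k = 0.0550 s⁻¹)
    dissolved substrate + coupling partner → target (k = 1.40 M⁻¹ s⁻¹)
    dissolved substrate + target → side product (k = 1.40 M⁻¹ s⁻¹)
    solid substrate → decomposition product (k = 2.80 × 10⁻⁵ s⁻¹)
    coupling partner → decomposed reagent (k = 0.0160 s⁻¹)
    2 coupling partner → self-condensation product (k = 0.440 M⁻¹ s⁻¹)

At 2.00 min the flask makes target at 0.292 of the rate at which it uses it up, so target is falling there. Its coupling partner is down to 2.65% of the charge, and target has dropped from 12.9% at 1.00 min. Carried onto this flask, the peak order of 0.781 predicts 17.2% after epsilon, whereas the flask and its epsilon result give a slope at 2.0 min of 0.575. Taken to the neighbour with 58 mM of coupling partner, the peak order predicts 20.5% and the slope of 0.575 predicts 17.0%, and that neighbour holds 16.5% of target.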